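Take Thursday's target curve first and read from it how long such a flask takes to finish.

| setting | Thursday's | midnight | dawn | noon | summer |
|---|---|---|---|---|---|
| substrate | 0.20 M | 0.10 M | 0.10 M | 0.10 M | 0.10 M |
| partner | 0.20 M | 0.200 M | 0.200 M | 0.200 M | 0.200 M |
| temperature | 60 °C | 60 °C | 20 °C | 40 °C | 80 °C |
| remark | run made earlier |  |  |  |  |
| time |  | 8.0 min | 8.0 min | 8.0 min | 8.0 min |

Thursday's run (percent of the substrate charged)

| time / min | target / % | over-reaction product / % | side product / % |
|---|---|---|---|
| 0.333 | 13.1 | 2.7 | 0.6 |
| 0.667 | 23.8 | 6.9 | 0.8 |
| 1.00 | 29.5 | 8.2 | 0.5 |
| 1.33 | 32.5 | 8.7 | 0.6 |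
| 1.50 | 33.2 | 9.3 | 0.9 |
| 2.00 | 35.8 | 9.0 | 0.7 |
| 2.50 | 36.5 | 8.8 | 1.0 |

(readings scatter by 0.3 percentage points)

- percentages count the substrate that a species holds: one side product counts as two
- the earlier runs do not show what temperature does; that part of a forecast is a guess

- the flask that comes out highest in share of target in all that became target or over-reaction product or side product, or "all alike" when all lie within 1.5 percentage points (midnight / dawn / noon / summer / all alike)
- share of target in all that became target or over-reaction product or side product, midnight
- share of target in all that became target or over-reaction product or side product, dawn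
- share of target in all that became target or over-reaction product or side product, noon
- share of target in all that became target or over-reaction product or side product, summer

I let target climb to its plateau at a rate proportional to what is still missing. That integrates in closed form to a missing part that falls by the factor e in each plateau time, the time the curve needs for that fall. With the last reading, 36.5%, as plateau and 23.8% at 0.667 min, I read 0.632 min, with the scatter of those readings in it.

The bench rule says a flask is finished after 5 plateau times and then shows the share of target among the three products, its selectivity. On Thursday's last reading that share is 78.8%. Midnight stands at Thursday's temperature and holds 12.7 plateau times, so I commit to that share for midnight, though I carry it over to half of Thursday's substrate.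

The border lies at a stretch of the plateau time by 2.53. Temperature is a guess here: if the rate doubles every 10 degrees, the plateau time stretches 4-fold at noon and 16-fold at dawn. Noon then holds 3.17 plateau times and dawn 0.791, both under the bar, so I expect both still moving and read no share for them from Thursday.

The forecast gives 74% for midnight, below mine, then 76% for dawn, 62% for noon and 82% for summer, and names summer. It says noon “is nearly equilibrated”, where I place noon under the bar.

The flasks give 81.3% at midnight, 45.1% at dawn, 42.8% at noon and 95.3% in summer, and summer is highest.

    substrate → open intermediate (k = 0.210 s⁻¹, Ea = 84.0 kJ mol⁻¹)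
    partner → second intermediate (k = 0.0530 s⁻¹, Ea = 99.0 kJ mol⁻¹)
    open intermediate + second intermediate → target (k = 0.230 M⁻¹ s⁻¹, Ea = 51.0 kJ mol⁻¹)
    2 second intermediate → homo product (k = 0.440 M⁻¹ s⁻¹, Ea = 47.0 kJ mol⁻¹)
    partner + target → over-reaction product (k = 0.290 M⁻¹ s⁻¹, Ea = 42.0 kJ mol⁻¹)
    substrate + target → side product (k = 0.210 M⁻¹ s⁻¹, Ea = 69.0 kJ mol⁻¹)
    (constants at 60 °C)

At noon, at 1.63 min, the half-life of partner by its passing into second intermediate is 2.1 min, longer than the 0.38 min of substrate by its passing into open intermediate, and noon's target stands at 23.2% after 8.00 min and at 31.1% after 80.0 min. The neighbour, noon read at 30 min, counts 11.9 of my guessed stretched plateau times, and it holds target at 30.8% with a share of 48.1%.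

The numbers in the tables stem from a simulated flask for an exercise, and the scatter is random.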